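**Plan**

- Retrosynthesis: the 4'-O-pivaloyl group is cut first. Ring C is then cut at O1–C2 and C4a–C4 together, which gives 5-methoxy-2-prenylresorcinol (ring A with the prenyl group in place) and an enantiopure trans-3-aryl-2,3-epoxypropanal (C2–C3–C4 plus ring B).
- Enabling feature: the resorcinol has a mirror plane through its prenyl-bearing and methoxy-bearing carbons. Its two O–H/ortho C–H pairs are therefore equivalent, and each C–H carbon (future C4a) is ortho/para to three oxygen donors. Either pair gives the same 5-OMe/7-OH/8-prenyl chroman; the partner offers an aldehyde carbon (C4) to that ring carbon and a benzylic epoxide carbon (C2) to the phenol oxygen (O1).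
- Forward order: ring A fragment (steps 1–3), epoxy aldehyde (steps 4–7), one titanium-templated annulation that closes ring C (step 8), ester cleavage (step 9).
- Stereochemistry: C3 comes from a Sharpless asymmetric epoxidation; C2 comes from the same epoxide by inversion at ring closure; C4 comes from Felkin–Anh addition next to C3.

Key step: step 8

Remark on the chemistry: the SMILES is read as the (2R,3S,4S) isomer (ring C 2,3-trans-3,4-cis), and the route is planned for that configuration.

**Route**

Step 1
Reactants: 1 5-methoxybenzene-1,3-diol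
Product: 2 1-methoxy-3,5-bis(methoxymethoxy)benzene
Conditions: MOMCl (2.5 equiv), i-Pr2NEt (3 equiv), CH2Cl2, 0 °C → rt
Reagents that add atoms: chloromethyl methyl ether, COCCl
Why: O-alkylation of both phenols (Williamson-type acetal protection) installs two strong ortho-directing groups that flank the carbon to be prenylated.

Step 2
Reactants: 2 1-methoxy-3,5-bis(methoxymethoxy)benzene
Product: 4 5-methoxy-1,3-bis(methoxymethoxy)-2-(3-methylbut-2-en-1-yl)benzene, via aryllithium 3 (not isolated)
Conditions: n-BuLi (1.2 equiv), THF, 0 °C; then CuI (10 mol%), prenyl bromide, −78 °C → rt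
Reagents that add atoms: 1-bromo-3-methylbut-2-ene (prenyl bromide), CC(C)=CCBr
Why: Directed ortho-metalation should take place at the carbon between the two OMOM groups (doubly chelated site), and copper-catalysed SN2 allylation of the aryllithium keeps the linear 3,3-dimethylallyl connectivity.

Step 3
Reactants: 4 5-methoxy-1,3-bis(methoxymethoxy)-2-(3-methylbut-2-en-1-yl)benzene
Product: 5 5-methoxy-2-(3-methylbut-2-en-1-yl)benzene-1,3-diol
Conditions: HCl (3 M aq), MeOH, rt
Reagents that add atoms: none
Why: Acid-catalysed acetal methanolysis should free both phenols under conditions mild enough for the trisubstituted alkene and gives the mirror-symmetric resorcinol needed for the annulation.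

Step 4
Reactants: 6 methyl (E)-3-(4-hydroxyphenyl)prop-2-enoate
Product: 7 4-[(E)-3-hydroxyprop-1-en-1-yl]phenol
Conditions: DIBAL-H (4 equiv), toluene/THF, −78 → 0 °C; aq. Rochelle salt
Reagents that add atoms: none
Why: Hydride 1,2-reduction of the conjugated ester (the phenol is masked in the flask as its aluminium phenoxide) should give the E allylic alcohol with the alkene untouched.

Step 5
Reactants: 7 4-[(E)-3-hydroxyprop-1-en-1-yl]phenol
Product: 8 4-[(E)-3-hydroxyprop-1-en-1-yl]phenyl 2,2-dimethylpropanoate
Conditions: PivCl (1.05 equiv), NaOH (1 M aq), n-Bu4NHSO4 (cat.), CH2Cl2, 0 °C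
Reagents that add atoms: pivaloyl chloride, CC(C)(C)C(=O)Cl
Why: Schotten–Baumann acylation under phase transfer acylates only the ionised phenol, and the ester makes ring B a weaker donor so that the later aryl epoxide is stable and opens with inversion.

Step 6
Reactants: 8 4-[(E)-3-hydroxyprop-1-en-1-yl]phenyl 2,2-dimethylpropanoate
Product: 9 4-[(2S,3S)-3-(hydroxymethyl)oxiran-2-yl]phenyl 2,2-dimethylpropanoate
Conditions: Ti(OiPr)4 (10 mol%), L-(+)-diethyl tartrate (12 mol%), t-BuOOH (2 equiv), 4 Å sieves, CH2Cl2, −20 °C
Reagents that add atoms: tert-butyl hydroperoxide, CC(C)(C)OO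
Why: Sharpless asymmetric epoxidation of the E allylic alcohol with L-(+)-tartrate should give the (2S,3S)-epoxy alcohol, which fixes C3 and, latently, C2 of the flavan.

Step 7
Reactants: 9 4-[(2S,3S)-3-(hydroxymethyl)oxiran-2-yl]phenyl 2,2-dimethylpropanoate
Product: 10 4-[(2S,3R)-3-formyloxiran-2-yl]phenyl 2,2-dimethylpropanoate
Conditions: TEMPO (10 mol%), PhI(OAc)2 (1.1 equiv), CH2Cl2, rt; used without chromatography
Reagents that add atoms: none
Why: Oxoammonium (TEMPO) oxidation stops at the aldehyde under near-neutral conditions that should leave the epoxide and its alpha stereocentre untouched; the descriptor at the formyl-bearing carbon changes from S to R through the priority rules only.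

Step 8
Reactants: 5 5-methoxy-2-(3-methylbut-2-en-1-yl)benzene-1,3-diol; 10 4-[(2S,3R)-3-formyloxiran-2-yl]phenyl 2,2-dimethylpropanoate
Product: 13 4-[(2R,3S,4S)-3,4,7-trihydroxy-5-methoxy-8-(3-methylbut-2-en-1-yl)-3,4-dihydro-2H-chromen-2-yl]phenyl 2,2-dimethylpropanoate, via titanium aryloxide 11 (not isolated), via titanium-chelated epoxy alkoxide 12 (not isolated)
Conditions: 5 (1.5 equiv), Ti(OiPr)4 (1.5 equiv), toluene, rt, then evaporation of i-PrOH; CH2Cl2, −40 °C, slow addition of 10 (1.0 equiv); −40 → 20 °C; aq. NaHCO3/Rochelle salt; Et3N-deactivated silica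
Reagents that add atoms: none
Why: Proposed new method: the titanium aryloxide 11 binds the aldehyde of 10 and its ortho carbon adds through a six-membered cyclic transition state (C4a–C4, a phenolate aldol), after which the new C4 alkoxide and the epoxide oxygen chelate titanium in 12 and the aryl oxygen opens the activated epoxide at its benzylic carbon (O1–C2), so that a formal [3+3] annulation builds ring C in one flask. The closest known reaction types are the ortho-specific hydroxyalkylation of magnesium and titanium phenoxides with chiral alpha-oxygenated aldehydes, the Ti(OiPr)4-assisted opening of 2,3-epoxy alcohols at the carbon remote from the hydroxyl, and the aryl-directed endo cyclisation of phenolic epoxides to flavan-3-ols; joining them in one operation on a phenol and an epoxy aldehyde is the untested part. Ring C closes in the 6-endo-tet mode. C4 is set by Felkin–Anh attack anti to the epoxide C–O bond at C3 (3,4-anti in the chain, 3,4-cis in the ring, 4S), C2 is set by SN2 inversion at the benzylic epoxide carbon (2,3-trans, 2R), and C3 keeps the configuration given by the Sharpless epoxidation. The step needs C- over O-attack and mono- over bis-annulation, which the mirror symmetry of 5, the three oxygen donors around the reacting carbon, the titanium template and the excess of 5 should secure, and it needs 6-endo over 5-exo opening with clean inversion, which the benzylic position, the chelate that exposes the remote carbon and the electron-poor pivaloyloxy ring B (no free benzylic cation) should secure.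

Step 9
Reactants: 13 4-[(2R,3S,4S)-3,4,7-trihydroxy-5-methoxy-8-(3-methylbut-2-en-1-yl)-3,4-dihydro-2H-chromen-2-yl]phenyl 2,2-dimethylpropanoate
Product: 14 (2R,3S,4S)-2-(4-hydroxyphenyl)-5-methoxy-8-(3-methylbut-2-en-1-yl)-3,4-dihydro-2H-chromene-3,4,7-triol
Conditions: K2CO3 (0.3 equiv), degassed MeOH, 0 °C → rt; pH 7 phosphate buffer
Reagents that add atoms: none
Why: Base-catalysed transesterification of the aryl ester with methanol frees the phenol without acid, hydrogenolysis or heat, so the prenyl alkene and the ionisable C4 carbinol should be preserved and no stereocentre is touched.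

**Compound list**

1 | 5-methoxybenzene-1,3-diol (5-methoxyresorcinol) | COc1cc(O)cc(O)c1 | starting material
2 | 1-methoxy-3,5-bis(methoxymethoxy)benzene | COCOc1cc(OC)cc(OCOC)c1 | intermediate
3 | [4-methoxy-2,6-bis(methoxymethoxy)phenyl]lithium | COCOc1cc(OC)cc(OCOC)c1[Li] | intermediate (not isolated)
4 | 5-methoxy-1,3-bis(methoxymethoxy)-2-(3-methylbut-2-en-1-yl)benzene | COCOc1cc(OC)cc(OCOC)c1CC=C(C)C | intermediate
5 | 5-methoxy-2-(3-methylbut-2-en-1-yl)benzene-1,3-diol | COc1cc(O)c(CC=C(C)C)c(O)c1 | intermediate
6 | methyl (E)-3-(4-hydroxyphenyl)prop-2-enoate (methyl p-coumarate) | COC(=O)/C=C/c1ccc(O)cc1 | starting material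
7 | 4-[(E)-3-hydroxyprop-1-en-1-yl]phenol (p-coumaryl alcohol) | OC/C=C/c1ccc(O)cc1 | intermediate
8 | 4-[(E)-3-hydroxyprop-1-en-1-yl]phenyl 2,2-dimethylpropanoate | CC(C)(C)C(=O)Oc1ccc(/C=C/CO)cc1 | intermediate
9 | 4-[(2S,3S)-3-(hydroxymethyl)oxiran-2-yl]phenyl 2,2-dimethylpropanoate | OC[C@H]1[C@H](c2ccc(OC(=O)C(C)(C)C)cc2)O1 | intermediate
10 | 4-[(2S,3R)-3-formyloxiran-2-yl]phenyl 2,2-dimethylpropanoate, equal to (2R,3S)-3-[4-(pivaloyloxy)phenyl]oxirane-2-carbaldehyde | O=C[C@H]1[C@H](c2ccc(OC(=O)C(C)(C)C)cc2)O1 | intermediate
11 | [3-hydroxy-5-methoxy-2-(3-methylbut-2-en-1-yl)phenoxy]tri(propan-2-yloxy)titanium | COc1cc(O)c(CC=C(C)C)c(O[Ti](OC(C)C)(OC(C)C)OC(C)C)c1 | intermediate (not isolated)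
12 | six-membered titanium chelate (aryl oxygen and C4 oxygen on Ti(OiPr)2) of the (S)-carbinol adduct of 5 and 10, epoxide intact | COc1cc(O)c(CC=C(C)C)c2O[Ti](OC(C)C)(OC(C)C)O[C@@H](c12)[C@H]1[C@H](c2ccc(OC(=O)C(C)(C)C)cc2)O1 | intermediate (not isolated)
13 | 4-[(2R,3S,4S)-3,4,7-trihydroxy-5-methoxy-8-(3-methylbut-2-en-1-yl)-3,4-dihydro-2H-chromen-2-yl]phenyl 2,2-dimethylpropanoate | COc1cc(O)c(CC=C(C)C)c2c1[C@H](O)[C@H](O)[C@@H](c1ccc(OC(=O)C(C)(C)C)cc1)O2 | intermediate
14 | (2R,3S,4S)-2-(4-hydroxyphenyl)-5-methoxy-8-(3-methylbut-2-en-1-yl)-3,4-dihydro-2H-chromene-3,4,7-triol (5-O-methyl-8-prenylafzelechin-4beta-ol) | COc1cc(O)c(CC=C(C)C)c2c1[C@H](O)[C@H](O)[C@@H](c1ccc(O)cc1)O2 | target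

**Totals**

Total step count: 9. Longest linear sequence: 6 steps (steps 4, 5, 6, 7, 8, 9, from methyl p-coumarate).

**Steps most likely to fail**

1. Step 8 (proposed new method). Possible failure processes: poor facial selectivity in the aldehyde addition (C4 epimers); competing 5-exo opening of the epoxide; a second annulation at the remaining hydroxyl and ring C–H; ionisation of the C4 carbinol followed by capture by excess 5.

2. Step 9. Possible failure process: slow methanolysis of the hindered aryl ester keeps the phenoxide-rich product in base for a long time, where air oxidation of ring A and opening of the O1–C2 bond through a ring B quinone methide (loss of the C2 configuration) may set in.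
Fallback (sets out from 7, returns at 14): the pivalate is replaced by an allyl carbonate that is removed under neutral conditions. 7 is acylated at the phenol with allyl chloroformate (NaOH aq, CH2Cl2, n-Bu4NHSO4, 0 °C) to give allyl 4-[(E)-3-hydroxyprop-1-en-1-yl]phenyl carbonate F1. Sharpless epoxidation as in step 6 gives allyl 4-[(2S,3S)-3-(hydroxymethyl)oxiran-2-yl]phenyl carbonate F2. TEMPO/PhI(OAc)2 gives allyl 4-[(2S,3R)-3-formyloxiran-2-yl]phenyl carbonate F3. Annulation with 5 through 11 as in step 8 passes through the titanium-chelated allyl carbonate analogue of 12 F4 and gives allyl 4-[(2R,3S,4S)-3,4,7-trihydroxy-5-methoxy-8-(3-methylbut-2-en-1-yl)-3,4-dihydro-2H-chromen-2-yl]phenyl carbonate F5. Pd(PPh3)4 (zerovalent palladium, 2 mol%) with morpholine in THF at 20 °C then cleaves the allyl carbonate by pi-allyl formation and decarboxylation and gives 14.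

3. Step 3. Possible failure process: protonation of the trisubstituted alkene during acetal cleavage, followed by ring closure onto the freed ortho hydroxyl (2,2-dimethylchroman formation) or by addition of methanol.
Fallback (sets out from 1, returns at 5): protection and deprotection are avoided. Unprotected 1 is prenylated directly with 3-methylbut-2-en-1-ol on acidic alumina (1,2-dichloroethane, reflux), an ortho-selective allylation of free phenols that should favour the carbon flanked by both hydroxyls. Steps 1 to 3 are then not needed, and this fallback makes no compound outside the list (F0).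

**Further compounds**

F1 | step 9 | allyl 4-[(E)-3-hydroxyprop-1-en-1-yl]phenyl carbonate | C=CCOC(=O)Oc1ccc(/C=C/CO)cc1
F2 | step 9 | allyl 4-[(2S,3S)-3-(hydroxymethyl)oxiran-2-yl]phenyl carbonate | OC[C@H]1[C@H](c2ccc(OC(=O)OCC=C)cc2)O1
F3 | step 9 | allyl 4-[(2S,3R)-3-formyloxiran-2-yl]phenyl carbonate | O=C[C@H]1[C@H](c2ccc(OC(=O)OCC=C)cc2)O1
F4 | step 9 | titanium chelate (aryl oxygen and C4 oxygen on Ti(OiPr)2) of the (S)-carbinol adduct of 5 and F3, epoxide intact | COc1cc(O)c(CC=C(C)C)c2O[Ti](OC(C)C)(OC(C)C)O[C@@H](c12)[C@H]1[C@H](c2ccc(OC(=O)OCC=C)cc2)O1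
F5 | step 9 | allyl 4-[(2R,3S,4S)-3,4,7-trihydroxy-5-methoxy-8-(3-methylbut-2-en-1-yl)-3,4-dihydro-2H-chromen-2-yl]phenyl carbonate | COc1cc(O)c(CC=C(C)C)c2c1[C@H](O)[C@H](O)[C@@H](c1ccc(OC(=O)OCC=C)cc1)O2
F0 | step 3 | none | none
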